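If the run has to stop at 12 h, charge violet, whose 4 mol% is the largest loading of the row. You suspect that twice the loading buys what extra time buys, and the catalyst balance supports that.

common to all: substrate 20 mM
- maple: free catalyst 0.48 mol%; run made earlier
- larch: free catalyst 1.3 mol%; run made earlier
- alder: free catalyst 3.5 mol%; run made earlier
- amber: free catalyst 0.5 mol%; time 12 h
- ochre: free catalyst 1 mol%; time 12 h
- grey: free catalyst 2 mol%; time 12 h
- violet: free catalyst 4 mol%; time 12 h

| run | time / h | product / % | substrate / % |
|---|---|---|---|
| maple | 1.50 | 5 | 96 |
| maple | 3.00 | 5 | 93 |
| maple | 5.00 | 8 | 88 |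
| maple | 6.00 | 11 | 89 |
| maple | 8.00 | 16 | 87 |
| larch | 1.50 | 6 | 93 |
| larch | 3.00 | 13 | 85 |
| larch | 5.00 | 22 | 77 |
| larch | 6.00 | 27 | 73 |
| larch | 8.00 | 32 | 67 |
| alder | 0.833 | 9 | 85 |
| alder | 2.00 | 24 | 75 |
| alder | 4.00 | 40 | 60 |
| alder | 6.00 | 53 | 46 |
| alder | 8.00 | 60 | 37 |

(scatter of a reading: 1.5 percentage points)

- a reading or a percentage of product counts all its forms, free or not
- "hardly changes" means that all values lie within two and a half points (for a concentration: within two and a half percent of the largest)

1. amount of product at the end, in percent of the substrate charged for amber, ochre, grey, violet, in this order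
2. the course of these numbers from the first flask to the last (rises all the way / falls all the way / falls, then rises / hardly changes / rises, then falls)

Free catalyst is charged in far smaller amount than the product it makes: alder reached 60 % product from 3.5 mol%, a turnover number of 17.1. So the catalyst keeps coming back, and we take its total over all its forms as constant. We assume that the working share of that total depends on the mixture and not on the loading. Then time and loading enter as a product.

Multiply a flask's time by its loading over alder's: violet's 12 h become 13.7 h, its alder-equivalent time θ, a time normalised by catalyst loading. As a check, larch at 8.00 h has θ = 2.97 h, where alder's curve gives 31.8 % and larch read 32 %.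

Amber, ochre and grey have θ = 1.71 h, 3.43 h and 6.86 h. Straight lines between alder's readings give 20.3 %, 35.4 % and 56.0 %. Violet lies beyond alder's last reading, so we continue alder's last stretch of substrate decay, 0.109 h⁻¹, and, counting what is not substrate as product, reach 80.1 %, an extrapolation past the readings. Our row therefore rises from amber to violet.

The forecast reads 22 %, 36 %, 56 % and 73 %, course rises all the way, from an “approach to a plateau near 80%”, and it parts from our reckoning at violet, where it stands lower.

The flasks give 21.5 %, 36.6 %, 56.8 % and 78.2 %, so the row rises all the way.

free catalyst + product ⇌ idle complex (K = 57.0 M⁻¹, k = 0.0364 M⁻¹ s⁻¹); catalyst intermediate B → free catalyst + product (k = 0.0431 s⁻¹); catalyst intermediate A → catalyst intermediate B (k = 0.0116 s⁻¹); substrate + free catalyst ⇌ catalyst intermediate A (K = 20.0 M⁻¹, k = 0.101 M⁻¹ s⁻¹) At the asked time, idle complex holds 45.5 % of violet's catalyst, and its product is counted in that 78.2 %. Violet's result belongs to θ = 13.7 h. Violet at 6.00 h has θ = 6.86 h, the same as grey at 12.0 h with 6.86 h, and violet then stood at 57.2 % product against grey's 56.8 %.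

The earlier runs and the new flask are simulated for substances that don't exist; noise was put on by code.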